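**Retrosynthetic overview**
1. Feature used: target 7 is a mirror-symmetric dimer. Two identical 2,3-dibromo-4,5-dihydroxyphenyl rings (A, A′) sit on the benzylic bridge C7–O–C7′. Each C7 lies para to a C4–OH, so the bridge is labile (para-quinone methide) and tolerates no late ether cleavage or hydrogenolysis.
2. Key disconnection: C7′–O, with both halves traced back to the same aldehyde 4. The two formyl carbons, both electrophilic (like polarity), are joined through the carbonyl oxygen of one of them by a hydride-driven reductive homo-etherification in the last step. The precursor holds half the atoms, and no benzylic alcohol, benzylic halide or isolated protected compound is needed.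
3. Aldehyde 4 goes back to vanillin 1. C3–Br is placed ortho to C4–OH and C2–Br para to C5–OMe (double SEAr while CHO occupies C1). The O-methyl group is removed before the bridge exists.
4. No ring is formed (both benzene rings come from 1) and there is no stereocentre to set.

Key step: step 3

Remark on the chemistry: the SMILES contains no stereocentre, stereoaxis or double-bond isomerism. The target is achiral, so "single enantiomer" requires no stereocontrol.

Step 1
Reactants: 1 vanillin (4-hydroxy-3-methoxybenzaldehyde)
Product: 3 5,6-dibromovanillin (2,3-dibromo-4-hydroxy-5-methoxybenzaldehyde), via 5-bromovanillin 2 (not isolated)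
Conditions: Br2 (1.05 equiv), AcOH, rt; then Fe powder (cat.), Br2 (1.2 equiv), rt → 50 °C; ice-water, filter
Reagents that add atoms: bromine, BrBr
Why: Two consecutive electrophilic aromatic brominations, in which the free C4–OH directs the first bromine ortho to itself (its para position carries CHO) and FeBr3-activated bromine then enters para to the OMe group, the only remaining site with para-donor activation (the other C–H is wedged between CHO and OMe), while in anhydrous AcOH the formyl group should not be displaced from C1.

Step 2
Reactants: 3 5,6-dibromovanillin
Product: 4 2,3-dibromo-4,5-dihydroxybenzaldehyde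
Conditions: BBr3 (2.5 equiv), CH2Cl2, −78 °C → rt; then ice-water
Reagents that add atoms: none
Why: Lewis-acid aryl methyl ether cleavage, in which boron binds the C4–O/C5–OMe pair, bromide removes the methyl group by SN2 and water hydrolyses the cyclic catechol borate; the formyl group and aryl bromides should survive at or below rt, and the step is placed here because the C7–O–C7′ bridge would not survive BBr3.

Step 3
Reactants: 4 2,3-dibromo-4,5-dihydroxybenzaldehyde (two molecules)
Product: 7 bis(2,3-dibromo-4,5-dihydroxybenzyl) ether (target), via 2,3-dibromo-4,5-bis(trimethylsilyloxy)benzaldehyde 5 (not isolated), via bis[2,3-dibromo-4,5-bis(trimethylsilyloxy)benzyl] ether 6 (not isolated)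
Conditions: (i) Me3SiCl (2.3 equiv), Et3N (2.4 equiv), CH2Cl2, 0 °C → rt; pentane, filter under Ar, evaporate; (ii) Et3SiH (1.1 equiv per CHO), Me3SiOTf (10 mol %), CH2Cl2 (0.5 M), −40 → 0 °C; (iii) dilute aq. HCl (cat.), THF/H2O, 0 °C
Reagents that add atoms: chlorotrimethylsilane, C[Si](C)(C)Cl (source of the Me3Si groups of 5 and 6, which are lost again on the way to 7)
Why: Reductive homo-etherification of an aromatic aldehyde (closest known type: the silyl triflate- or silyl iodide-catalysed reductive coupling of aldehydes with trialkylsilanes to symmetrical ethers): O-silyl-activated 5 takes hydride from Et3SiH to give ArCH2OSiR3, whose oxygen adds to a second activated molecule of 5, the mixed silyl acetal loses disiloxane, and the oxocarbenium ion ArCH=O(+)–CH2Ar takes the second hydride, so that the C7–O–C7′ bridge arises from two formyl carbons of like polarity and the carbonyl oxygen of one of them. No ring is closed and no stereocentre is formed. The ether must win over the silyl ether stage, over reductive loss of the benzylic oxygen and over C-benzylation at C6–H or ipso at C1: acetal formation and oxocarbenium reduction are known to outrun direct aldehyde reduction, only about one hydride per formyl group is supplied, and the C2/C3 bromines offset the para C4–O donor, so that 6 should not ionise at or below 0 °C and its rings are poor π-nucleophiles. The ionic hydride conditions (no metal, no radical chain) should leave the four C–Br bonds untouched. The transient Me3Si groups remove the acidic, chelating catechol protons that would consume silane and bind the catalyst, make the substrate soluble in CH2Cl2, and fall off in the dilute-acid work-up, the pH range in which a para-hydroxybenzyl ether is most stable, so that 7 never meets base or a separate deprotection reagent.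

**Compound list**
1 | vanillin (4-hydroxy-3-methoxybenzaldehyde) | O=Cc1ccc(O)c(OC)c1 | starting material
2 | 5-bromovanillin (3-bromo-4-hydroxy-5-methoxybenzaldehyde) | O=Cc1cc(Br)c(O)c(OC)c1 | intermediate (not isolated)
3 | 5,6-dibromovanillin (2,3-dibromo-4-hydroxy-5-methoxybenzaldehyde) | O=Cc1cc(OC)c(O)c(Br)c1Br | intermediate
4 | 2,3-dibromo-4,5-dihydroxybenzaldehyde | O=Cc1cc(O)c(O)c(Br)c1Br | intermediate
5 | 2,3-dibromo-4,5-bis(trimethylsilyloxy)benzaldehyde | O=Cc1cc(O[Si](C)(C)C)c(O[Si](C)(C)C)c(Br)c1Br | intermediate (not isolated)
6 | bis[2,3-dibromo-4,5-bis(trimethylsilyloxy)benzyl] ether | C[Si](C)(C)Oc1cc(COCc2cc(O[Si](C)(C)C)c(O[Si](C)(C)C)c(Br)c2Br)c(Br)c(Br)c1O[Si](C)(C)C | intermediate (not isolated)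
7 | bis(2,3-dibromo-4,5-dihydroxybenzyl) ether (achiral) | Oc1cc(COCc2cc(O)c(O)c(Br)c2Br)c(Br)c(Br)c1O | target

Total step count: 3. Longest linear sequence: 3.

**Steps most likely to fail**

Step 3 (key step).
- What may go wrong: the reaction may stop at the benzyl silyl ether, or it may run on to reductive loss of the benzylic oxygen. The aryl silyl ether oxygens may compete as nucleophiles for the activated aldehyde. Benzylic ionisation may lead to C-benzylation of a ring. Exchange of Me3Si for Et3Si on the phenol oxygens is harmless, since both are hydrolysed in stage (iii).
- Fallback: it sets out from 4 and returns at 7. It replaces the reductive union of two aldehydes with a dehydrative union of two alcohols. Compound 4 is reduced with NaBH4 in THF/H2O at 0 °C to 2,3-dibromo-4,5-dihydroxybenzyl alcohol F1. F1 is then kept at high concentration in MeNO2 with catalytic TsOH and 4 Å molecular sieves at rt. Ionisation assisted by the para C4–OH (para-quinone methide or para-hydroxybenzyl cation) and capture by the primary hydroxyl group of a second molecule of F1 should give 7. Low temperature and short contact time favour kinetic O-alkylation over C-alkylation.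

Step 1.
- What may go wrong: the second bromination of the deactivated ring may be slow, may continue to a third substitution, or may displace the formyl group.
- Fallback: it sets out from 1 and returns at 3, and it reverses the order in which the two bromines enter. Compound 1 is acetylated (Ac2O, pyridine) to 4-acetoxy-3-methoxybenzaldehyde F2. With the C4–O donor muted, bromination (Br2, KBr, H2O, rt) should go para to OMe and give 4-acetoxy-2-bromo-5-methoxybenzaldehyde F3. Acid hydrolysis (6 M HCl, 90 °C) frees 2-bromo-4-hydroxy-5-methoxybenzaldehyde F4. The liberated phenol then directs a catalyst-free bromination (Br2, AcOH, rt) into its only open ortho position to give 3.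

Step 2.
- What may go wrong: the boron halide may attack the formyl group, or bromine may migrate or be lost from the crowded vicinal dibromide under HBr and Lewis acid.
- Fallback: it sets out from 2, which is isolated after the first stage of step 1 by dilution with water, and returns at 4. The ether cleavage is moved ahead of the second bromination. BBr3 in CH2Cl2 converts 2 into 3-bromo-4,5-dihydroxybenzaldehyde F5. Br2 in AcOH without iron should then brominate para to the newly freed C5–OH to give 4. The second halogen is thus directed by a free hydroxyl group rather than a methoxy group, and no Lewis acid ever meets the dibromide.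

**Further compounds**
F1 | step 3 | 2,3-dibromo-4,5-dihydroxybenzyl alcohol | OCc1cc(O)c(O)c(Br)c1Br
F2 | step 1 | 4-acetoxy-3-methoxybenzaldehyde (vanillin acetate) | CC(=O)Oc1ccc(C=O)cc1OC
F3 | step 1 | 4-acetoxy-2-bromo-5-methoxybenzaldehyde (6-bromovanillin acetate) | CC(=O)Oc1cc(Br)c(C=O)cc1OC
F4 | step 1 | 2-bromo-4-hydroxy-5-methoxybenzaldehyde (6-bromovanillin) | O=Cc1cc(OC)c(O)cc1Br
F5 | step 2 | 3-bromo-4,5-dihydroxybenzaldehyde | O=Cc1cc(O)c(O)c(Br)c1
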